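**Retrosynthetic overview**
- Last disconnection (key step): both ring C–N bonds of the N‑methoxy‑4‑pyridone (N1–C2 and N1–C8a) → open‑chain 2‑methoxy‑1,3,5‑triketone + O‑methylhydroxylamine; the silyl ether is cleaved in the same flask.
- C2–C3 → dianion of a 2‑(methoxyacetyl)cyclohexanone + silyl‑protected methyl glycolate (Claisen).
- C4–C4a and C5–octyl → cyclohex‑2‑en‑1‑one + n‑octylmagnesium bromide + methoxyacetyl chloride in one pot; the C5 stereocentre is set here by copper‑catalysed asymmetric conjugate addition.
- Ring order: the carbocycle (ring A) comes intact from cyclohexenone; the pyridone (ring B) is the only ring formed, and it is formed last.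

Assumption: the Taniaphos enantiomer used is the one that gives the 3R conjugate adduct (I could not fix its descriptor from memory; its antipode gives 3S). This is checked on an aliquot quenched to 3‑octylcyclohexanone.

**Step 1**
Reactants: 1 cyclohex-2-en-1-one; 2 n-octylmagnesium bromide; 3 methoxyacetyl chloride
Product: 5 (3R)-2-(2-methoxyacetyl)-3-octylcyclohexan-1-one, via bromomagnesium (3R)-3-octylcyclohex-1-en-1-olate 4 (not isolated)
Conditions: CuCl (5 mol%), Taniaphos C43H39FeNP2 (6 mol%, enantiomer giving 3R), 2 (1.15 equiv), Et2O, 0 °C; then 3 (1.3 equiv), −78 → −20 °C; aq. NH4Cl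
Reagents that add atoms: none
Why: Copper‑catalysed enantioselective conjugate addition of a Grignard reagent (CuCl/ferrocenyl diphosphine) delivers octyl to one face of the enone and sets C3 (the later C5) as R, and the regiodefined magnesium enolate 4 is then C‑acylated by the acid chloride through a chelated six‑membered transition state (Claisen‑type acylation); C2 is enolisable and later becomes sp2, so its configuration does not matter.

**Step 2**
Reactants: 6 methyl glycolate
Product: 7 methyl 2-[(tert-butyldimethylsilyl)oxy]acetate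
Conditions: TBSCl (1.1 equiv), imidazole (2.2 equiv), DMF, 23 °C
Reagents that add atoms: tert-butyldimethylsilyl chloride (TBSCl), CC(C)(C)[Si](C)(C)Cl
Why: Standard imidazole‑promoted silylation of a primary alcohol (silyl ether protection); the silyl group prevents the later hydroxy‑triketone from closing to a 3(2H)‑furanone.

**Step 3**
Reactants: 5 (3R)-2-(2-methoxyacetyl)-3-octylcyclohexan-1-one; 7 methyl 2-[(tert-butyldimethylsilyl)oxy]acetate
Product: 9 (3R)-2-{4-[(tert-butyldimethylsilyl)oxy]-2-methoxy-3-oxobutanoyl}-3-octylcyclohexan-1-one, via dilithium dianion 8 (not isolated)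
Conditions: LiN(iPr)2 (2.0 equiv), THF, −78 → 0 °C; then 7 (1.0 equiv), −78 → −20 °C; AcOH
Reagents that add atoms: none
Why: Hauser–Harris dianion acylation (Claisen condensation): after the diketone C–H, the second proton is removed at the methoxy‑bearing CH2, which is about two pK units more acidic than the ring CH2 and gives a lithium‑chelated carbanion (as in the γ‑reactions of 4‑alkoxyacetoacetate dianions), and this γ‑carbon attacks ester 7; the C3 stereocentre is not acidic and is untouched.

**Step 4**
Reactants: 9 (3R)-2-{4-[(tert-butyldimethylsilyl)oxy]-2-methoxy-3-oxobutanoyl}-3-octylcyclohexan-1-one; 10 O-methylhydroxylamine hydrochloride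
Product: 13 (5R)-2-(hydroxymethyl)-1,3-dimethoxy-5-octyl-5,6,7,8-tetrahydroquinolin-4(1H)-one, via mono-O-methyl oxime 11 (not isolated), via silyl-protected pyridone 12 (not isolated)
Conditions: 10 (1.2 equiv), NaOAc (1.3 equiv), EtOH, 23 °C then 75 °C; then 2 M aq. HCl, 23 °C
Reagents that add atoms: none
Why: Proposed new method: a direct [5+1] condensative aza‑annulation of an open‑chain 2‑methoxy‑1,3,5‑triketone with an O‑alkylhydroxylamine to an N‑alkoxy‑4‑pyridone, forming both ring C–N bonds in one operation: at pH about 5 the α‑effect nucleophile MeONH2 forms the O‑methyl oxime at the least hindered terminal carbonyl (C2, giving 11), isoxazole closure is impossible because the oxygen is methylated, imine–enamine tautomerism gives an N‑methoxy enaminone whose N–H adds 6‑exo to the ring ketone, and loss of water aromatises to 12 (an oxime formed first at the ring ketone converges on the same ring, while one at the central carbonyl cannot close a six‑membered ring), after which aqueous acid removes the silyl group without touching the non‑acidic C5 centre; the closest known reaction type is the conversion of 1,3,5‑triketones or 4‑pyranones into 4‑pyridones with ammonia or primary amines and of 4‑pyranones into N‑hydroxy‑4‑pyridones with hydroxylamine, and to my knowledge the O‑alkylhydroxylamine variant on an open‑chain triketone has not been described.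

**Compound list**
1 | cyclohex-2-en-1-one | O=C1C=CCCC1 | starting material
2 | n-octylmagnesium bromide | CCCCCCCC[Mg]Br | starting material
3 | methoxyacetyl chloride | COCC(=O)Cl | starting material
4 | bromomagnesium (3R)-3-octylcyclohex-1-en-1-olate | CCCCCCCC[C@@H]1CCCC(O[Mg]Br)=C1 | intermediate
5 | (3R)-2-(2-methoxyacetyl)-3-octylcyclohexan-1-one (C2 epimers and enol forms) | CCCCCCCC[C@@H]1CCCC(=O)C1C(=O)COC | intermediate
6 | methyl glycolate | COC(=O)CO | starting material
7 | methyl 2-[(tert-butyldimethylsilyl)oxy]acetate | COC(=O)CO[Si](C)(C)C(C)(C)C | intermediate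
8 | dilithium (3R)-2-(2-methoxy-1-oxidoethenyl)-3-octylcyclohex-1-en-1-olate (dianion of 5) | [Li+].[Li+].CCCCCCCC[C@@H]1CCCC([O-])=C1C([O-])=COC | intermediate
9 | (3R)-2-{4-[(tert-butyldimethylsilyl)oxy]-2-methoxy-3-oxobutanoyl}-3-octylcyclohexan-1-one (tautomer and epimer mixture) | CCCCCCCC[C@@H]1CCCC(=O)C1C(=O)C(OC)C(=O)CO[Si](C)(C)C(C)(C)C | intermediate
10 | O-methylhydroxylamine hydrochloride | CON.Cl | starting material
11 | (3R)-2-{4-[(tert-butyldimethylsilyl)oxy]-2-methoxy-3-(methoxyimino)butanoyl}-3-octylcyclohexan-1-one | CCCCCCCC[C@@H]1CCCC(=O)C1C(=O)C(OC)C(=NOC)CO[Si](C)(C)C(C)(C)C | intermediate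
12 | (5R)-2-{[(tert-butyldimethylsilyl)oxy]methyl}-1,3-dimethoxy-5-octyl-5,6,7,8-tetrahydroquinolin-4(1H)-one | CCCCCCCC[C@@H]1CCCc2c1c(=O)c(OC)c(CO[Si](C)(C)C(C)(C)C)n2OC | intermediate
13 | (5R)-2-(hydroxymethyl)-1,3-dimethoxy-5-octyl-5,6,7,8-tetrahydroquinolin-4(1H)-one | CCCCCCCC[C@@H]1CCCc2c1c(=O)c(OC)c(CO)n2OC | target

**Step count**
Total steps: 4. Longest linear sequence: 3 (steps 1, 3, 4).

**Three steps most likely to fail**

Step 4 (the proposed new annulation). Possible failures are bis‑oximation, oximation at the central carbonyl, O‑cyclisation to the 4‑pyranone, or retro‑Claisen cleavage of the 2‑alkoxy‑diketone. The fallback uses known chemistry, sets out from 9 and comes back at 12. Triketone 9 is cyclodehydrated under neutral conditions (Ph3P, CCl4, THF) to the pyranone (5R)-2-{[(tert-butyldimethylsilyl)oxy]methyl}-3-methoxy-5-octyl-5,6,7,8-tetrahydro-4H-chromen-4-one F1. Heating F1 with NH2OH·HCl in pyridine (the classical pyranone‑to‑N‑hydroxypyridone ring opening and reclosure) gives (5R)-2-{[(tert-butyldimethylsilyl)oxy]methyl}-1-hydroxy-3-methoxy-5-octyl-5,6,7,8-tetrahydroquinolin-4(1H)-one F2. Methylation of F2 at the N–O oxygen with MeI and K2CO3 in DMF gives 12, which is desilylated with aqueous HCl as in the second stage of step 4.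

Step 3 (site of the second deprotonation). The ring CH2 next to the ring ketone could compete with the methoxy‑bearing CH2 and give the wrong triketone. The fallback sets out from enolate 4 and comes back at 9. Enolate 4 is acylated with acetyl chloride in place of 3 to give (3R)-2-acetyl-3-octylcyclohexan-1-one F3. Its dianion (LiN(iPr)2, 2 equiv) forms at the terminal methyl, following the established methyl‑before‑methylene order, and is acylated with 7 to give (3R)-2-{4-[(tert-butyldimethylsilyl)oxy]-3-oxobutanoyl}-3-octylcyclohexan-1-one F4. Diazo transfer (4‑acetamidobenzenesulfonyl azide, Et3N, MeCN) at the only doubly activated CH2 gives (3R)-2-{4-[(tert-butyldimethylsilyl)oxy]-2-diazo-3-oxobutanoyl}-3-octylcyclohexan-1-one F5. O–H insertion of the carbenoid from F5 into methanol, catalysed by Rh2(OAc)4, installs the methoxy group and gives 9.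

Step 1 (one‑pot acylation of the magnesium enolate). Possible failures are O‑acylation to the enol ester, or proton transfer from product to enolate that stalls conversion. The fallback sets out from enolate 4 and comes back at 5. Enolate 4 is trapped with Me3SiCl and Et3N to give the regiodefined silyl enol ether trimethyl{[(3R)-3-octylcyclohex-1-en-1-yl]oxy}silane F6, which is isolated. F6 is then C‑acylated with 3 under ZnCl2 mediation in CH2Cl2/Et2O (Mukaiyama‑type acylation of a silyl enol ether) to give 5.

**Further compounds**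
F1 | step 4 | (5R)-2-{[(tert-butyldimethylsilyl)oxy]methyl}-3-methoxy-5-octyl-5,6,7,8-tetrahydro-4H-chromen-4-one | CCCCCCCC[C@@H]1CCCc2c1c(=O)c(OC)c(CO[Si](C)(C)C(C)(C)C)o2
F2 | step 4 | (5R)-2-{[(tert-butyldimethylsilyl)oxy]methyl}-1-hydroxy-3-methoxy-5-octyl-5,6,7,8-tetrahydroquinolin-4(1H)-one | CCCCCCCC[C@@H]1CCCc2c1c(=O)c(OC)c(CO[Si](C)(C)C(C)(C)C)n2O
F3 | step 3 | (3R)-2-acetyl-3-octylcyclohexan-1-one | CCCCCCCC[C@@H]1CCCC(=O)C1C(C)=O
F4 | step 3 | (3R)-2-{4-[(tert-butyldimethylsilyl)oxy]-3-oxobutanoyl}-3-octylcyclohexan-1-one | CCCCCCCC[C@@H]1CCCC(=O)C1C(=O)CC(=O)CO[Si](C)(C)C(C)(C)C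
F5 | step 3 | (3R)-2-{4-[(tert-butyldimethylsilyl)oxy]-2-diazo-3-oxobutanoyl}-3-octylcyclohexan-1-one | CCCCCCCC[C@@H]1CCCC(=O)C1C(=O)C(=[N+]=[N-])C(=O)CO[Si](C)(C)C(C)(C)C
F6 | step 1 | trimethyl{[(3R)-3-octylcyclohex-1-en-1-yl]oxy}silane | CCCCCCCC[C@@H]1CCCC(O[Si](C)(C)C)=C1
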